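**Retrosynthetic overview**

1. The strategy rests on ring A: C5 (CH3, OH) and C6 (OH, chain carbon C7) are adjacent fully substituted carbinols with cis hydroxyls, both trans to the C3 hydroxyl. The C5–C6 bond is cut as a pinacol bond, which opens ring A to an acyclic C6 α-keto ester / C5 methyl ketone whose only stereocentre (C3) comes from (R)-epichlorohydrin.
2. Ring A is the only ring that is built (step 7). Ring B is taken intact from (4R,6R)-actinol through its enol triflate and a Sonogashira coupling (C6'–C7').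
3. Chain: C7=C8 by Horner–Wadsworth–Emmons olefination of the ring A C7 aldehyde (gives the C15 dienal). C11'=C12' by E-selective Wittig reaction of the ring B C15 tributylphosphonium salt with the C10 dialdehyde (gives the C25 unit).
4. Last C=C bond: C11=C12, by Wittig reaction of the C25 ylide with the ring A dienal. Ring A is the electrophile so that no carbanion is conjugated to C7 next to the C6 oxygen. Fluoride then removes the four silyl groups.

Key step: step 7

Numbering: carotenoid numbering is used for the target and late intermediates (ring A: C1 gem-dimethyl, C3, C5, C6; chain C7–C15 and C15'–C7'; ring B primed).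

Assumption: (4R,6R)-4-hydroxy-2,2,6-trimethylcyclohexanone (actinol), 2,7-dimethylocta-2,4,6-trienedial and diethyl (3-cyano-2-methylallyl)phosphonate are taken as catalogue chemicals; the phosphonate is used as supplied (E/Z mixture) because its allylic anion equilibrates before it reacts.

**Route**

Step 1
Reactants: 1 (R)-epichlorohydrin; 2 isopropenylmagnesium bromide
Product: 3 (2R)-1-chloro-4-methylpent-4-en-2-ol
Conditions: CuI (10 mol %), THF, −40 → −20 °C; aq. NH4Cl
Reagents that add atoms: none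
Why: Copper-catalysed Grignard opening of the epoxide at its unsubstituted carbon (SN2) breaks no bond to the stereocentre, so the chlorohydrin keeps the configuration of 1.

Step 2
Reactants: 3 (2R)-1-chloro-4-methylpent-4-en-2-ol
Product: 4 (2R)-2-(2-methylprop-2-en-1-yl)oxirane
Conditions: NaOH (powder), Et2O, rt; distilled and used as a solution
Reagents that add atoms: none
Why: Intramolecular Williamson etherification in which the alkoxide displaces the primary chloride, so the carbinol carbon keeps its configuration.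

Step 3
Reactants: 4 (2R)-2-(2-methylprop-2-en-1-yl)oxirane; 5 isobutyric acid
Product: 8 (5R)-3,3-dimethyl-5-(2-methylprop-2-en-1-yl)oxolan-2-one, via isobutyric acid dianion 6 (not isolated), via hydroxy carboxylate 7 (not isolated)
Conditions: 5, LiN(iPr)2 (2.2 equiv), THF, 0 → 45 °C; then 4, 0 °C → rt; aq. HCl; TsOH (cat.), CH2Cl2, rt
Reagents that add atoms: none
Why: Carboxylic acid dianion alkylation: the dianion opens the terminal epoxide at CH2 by SN2 and the γ-hydroxy acid lactonises on acidification, helped by the gem-dimethyl group, without touching the carbinol centre.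

Step 4
Reactants: 8 (5R)-3,3-dimethyl-5-(2-methylprop-2-en-1-yl)oxolan-2-one; 9 ethyl vinyl ether
Product: 11 (6R)-2-ethoxy-6-hydroxy-4,4,8-trimethylnona-1,8-dien-3-one, via 1-ethoxyvinyllithium 10 (not isolated)
Conditions: 9, t-BuLi, THF, −78 → 0 °C; then 8, −78 °C; H2O quench at −78 °C (kept at pH 7–8)
Reagents that add atoms: none
Why: Single addition of an α-alkoxyvinyl organolithium to a lactone (acyl substitution that stops at the ketone because the lithium hemiketalate survives until the quench), the 1-ethoxyvinyl group serving as a masked ethoxycarbonyl group.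

Step 5
Reactants: 11 (6R)-2-ethoxy-6-hydroxy-4,4,8-trimethylnona-1,8-dien-3-one (in equilibrium with its cyclic hemiketal)
Product: 12 (6R)-6-[(tert-butyldimethylsilyl)oxy]-2-ethoxy-4,4,8-trimethylnona-1,8-dien-3-one
Conditions: TBSCl, imidazole, DMF, rt
Reagents that add atoms: tert-butyldimethylsilyl chloride, CC(C)(C)[Si](C)(C)Cl
Why: Silyl ether formation under conditions where ring–chain tautomerism is fast, so the unhindered open-chain secondary alcohol is silylated while the tertiary hemiketal hydroxyl is too hindered for TBSCl.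

Step 6
Reactants: 12 (6R)-6-[(tert-butyldimethylsilyl)oxy]-2-ethoxy-4,4,8-trimethylnona-1,8-dien-3-one
Product: 13 ethyl (5S)-5-[(tert-butyldimethylsilyl)oxy]-3,3-dimethyl-2,7-dioxooctanoate
Conditions: O3, CH2Cl2, −78 °C; then Me2S, −78 °C → rt; used without delay
Reagents that add atoms: ozone, [O-][O+]=O
Why: Ozonolysis with reductive work-up cleaves both 1,1-disubstituted alkenes at once, the enol ether giving the ethyl ester of the α-keto ester and the isopropenyl group the methyl ketone, while the silyl ether is inert.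

Step 7
Reactants: 13 ethyl (5S)-5-[(tert-butyldimethylsilyl)oxy]-3,3-dimethyl-2,7-dioxooctanoate
Product: 14 ethyl (1S,2R,4S)-4-[(tert-butyldimethylsilyl)oxy]-1,2-dihydroxy-2,6,6-trimethylcyclohexane-1-carboxylate
Conditions: SmI2 (2.5 equiv, 0.05 M), THF, −78 °C, slow addition of 13, no proton donor; −78 → −20 °C; then H2O, aq. potassium sodium tartrate
Reagents that add atoms: none
Why: Proposed new method: divalent samarium transfers one electron to the α-keto ester carbonyl (C6), by far the most easily reduced group, giving a ketyl chelated by the ester oxygen; this radical adds to the samarium-bound C5 ketone carbon and a second electron converts the resulting oxygen radical into the trivalent samarium diolate, so the C5–C6 bond and both tertiary carbinols form in one operation. The closest known reaction type is the SmI2 pinacol cyclisation of 1,6-keto aldehydes and 1,6-diketones to cis-cyclohexane-1,2-diols; what is untested is a neopentyl α-keto ester as the ketyl partner adding to a plain methyl ketone. Ring A closes in a 6-exo-trig mode. The cis relation of the C5 and C6 hydroxyls is controlled by the one samarium that bridges both oxygens in the transition state, and their trans relation to the C3 silyloxy group by a chair in which the C3 silyloxy group and the C5 methyl are equatorial, since the other cis-diol would need the C5 methyl axial against the axial C1 methyl. The step needs reduction of the keto ester in preference to the methyl ketone and cyclisation faster than simple reduction or dimerisation of the ketyl; the large gap in reduction potential, the absence of a proton donor before the quench, high dilution and the folding effect of the C1 gem-dimethyl group are expected to secure this. The C3 stereocentre is not touched.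

Step 8
Reactants: 14 ethyl (1S,2R,4S)-4-[(tert-butyldimethylsilyl)oxy]-1,2-dihydroxy-2,6,6-trimethylcyclohexane-1-carboxylate
Product: 15 ethyl (1S,2R,4S)-4-[(tert-butyldimethylsilyl)oxy]-2,6,6-trimethyl-1,2-bis[(trimethylsilyl)oxy]cyclohexane-1-carboxylate
Conditions: TMSOTf (3 equiv), 2,6-lutidine, CH2Cl2, −78 → 0 °C
Reagents that add atoms: trimethylsilyl trifluoromethanesulfonate, C[Si](C)(C)OS(=O)(=O)C(F)(F)F
Why: Silylation with the silyl triflate is strong enough for both hindered tertiary hydroxyls and blocks the α-ketol shift that a free C6 hydroxyl would allow once C7 is an aldehyde, while remaining removable by fluoride at the end.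

Step 9
Reactants: 15 ethyl (1S,2R,4S)-4-[(tert-butyldimethylsilyl)oxy]-2,6,6-trimethyl-1,2-bis[(trimethylsilyl)oxy]cyclohexane-1-carboxylate
Product: 16 [(1R,2R,4S)-4-[(tert-butyldimethylsilyl)oxy]-2,6,6-trimethyl-1,2-bis[(trimethylsilyl)oxy]cyclohexyl]methanol
Conditions: iBu2AlH (4 equiv), CH2Cl2, −78 → 0 °C; aq. potassium sodium tartrate, cold
Reagents that add atoms: none
Why: Hydride reduction of the ester to the primary alcohol with iBu2AlH, to which silyl ethers are inert, the aluminium alkoxide being quenched cold so that no silyl group migrates (the descriptor at C1 changes only by priority).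

Step 10
Reactants: 16 [(1R,2R,4S)-4-[(tert-butyldimethylsilyl)oxy]-2,6,6-trimethyl-1,2-bis[(trimethylsilyl)oxy]cyclohexyl]methanol
Product: 17 (1S,2R,4S)-4-[(tert-butyldimethylsilyl)oxy]-2,6,6-trimethyl-1,2-bis[(trimethylsilyl)oxy]cyclohexane-1-carbaldehyde
Conditions: Dess–Martin periodinane, NaHCO3, CH2Cl2, 0 °C → rt
Reagents that add atoms: none
Why: Dess–Martin oxidation of the neopentyl-type primary alcohol to a non-enolisable aldehyde under buffered conditions that spare the trimethylsilyl ethers.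

Step 11
Reactants: 17 (1S,2R,4S)-4-[(tert-butyldimethylsilyl)oxy]-2,6,6-trimethyl-1,2-bis[(trimethylsilyl)oxy]cyclohexane-1-carbaldehyde; 18 diethyl [(2E)-3-cyano-2-methylprop-2-en-1-yl]phosphonate
Product: 20 (2E,4E)-5-[(1S,2R,4S)-4-[(tert-butyldimethylsilyl)oxy]-2,6,6-trimethyl-1,2-bis[(trimethylsilyl)oxy]cyclohexyl]-3-methylpenta-2,4-dienenitrile, via lithiated phosphonate 19 (not isolated)
Conditions: 18, n-BuLi, THF/DMPU, −78 → 0 °C; then 17, −78 °C → rt
Reagents that add atoms: none
Why: Horner–Wadsworth–Emmons olefination in which the small conjugation-stabilised phosphonate anion adds to the hindered non-enolisable aldehyde and phosphate elimination gives the (7E) alkene, the C9=C10 bond settling mainly as E (a minor 9Z isomer would be removed by chromatography).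

Step 12
Reactants: 20 (2E,4E)-5-[(1S,2R,4S)-4-[(tert-butyldimethylsilyl)oxy]-2,6,6-trimethyl-1,2-bis[(trimethylsilyl)oxy]cyclohexyl]-3-methylpenta-2,4-dienenitrile
Product: 22 (2E,4E)-5-[(1S,2R,4S)-4-[(tert-butyldimethylsilyl)oxy]-2,6,6-trimethyl-1,2-bis[(trimethylsilyl)oxy]cyclohexyl]-3-methylpenta-2,4-dienal, via N-aluminio aldimine 21 (not isolated)
Conditions: iBu2AlH (1.5 equiv), toluene, −78 °C; then wet SiO2, 0 °C
Reagents that add atoms: water, O
Why: Partial reduction of the conjugated nitrile by iBu2AlH stops at the N-aluminio aldimine, which is hydrolysed on wet silica without acid, so the allylic C6 silyl ether and the double-bond geometry are kept.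

Step 13
Reactants: 23 (4R,6R)-4-hydroxy-2,2,6-trimethylcyclohexan-1-one
Product: 24 (4R,6R)-4-[(tert-butyldimethylsilyl)oxy]-2,2,6-trimethylcyclohexan-1-one
Conditions: TBSCl, imidazole, DMF, rt
Reagents that add atoms: tert-butyldimethylsilyl chloride, CC(C)(C)[Si](C)(C)Cl
Why: Standard silyl ether formation on the secondary hydroxyl, which does not affect either stereocentre.

Step 14
Reactants: 24 (4R,6R)-4-[(tert-butyldimethylsilyl)oxy]-2,2,6-trimethylcyclohexan-1-one
Product: 26 (4R)-4-[(tert-butyldimethylsilyl)oxy]-2,6,6-trimethylcyclohex-1-en-1-yl trifluoromethanesulfonate, via lithium enolate 25 (not isolated)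
Conditions: LiN(iPr)2, THF, −78 °C; then PhNTf2, −78 °C → rt; H2O
Reagents that add atoms: N-phenylbis(trifluoromethanesulfonimide), O=S(=O)(N(c1ccccc1)S(=O)(=O)C(F)(F)F)C(F)(F)F
Why: Enol triflate formation in which the only α-hydrogen (at C6 of the ketone) is removed and the enolate is O-sulfonylated, giving one tetrasubstituted enol triflate; the C6 stereocentre is deliberately lost and the carbinol centre is untouched.

Step 15
Reactants: 26 (4R)-4-[(tert-butyldimethylsilyl)oxy]-2,6,6-trimethylcyclohex-1-en-1-yl trifluoromethanesulfonate; 27 (2E)-3-methylpent-2-en-4-yn-1-ol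
Product: 28 (2E)-5-[(4R)-4-[(tert-butyldimethylsilyl)oxy]-2,6,6-trimethylcyclohex-1-en-1-yl]-3-methylpent-2-en-4-yn-1-ol
Conditions: Pd(PPh3)4 (5 mol %), CuI (10 mol %), iPr2NH, DMF, rt
Reagents that add atoms: none
Why: Sonogashira coupling of the alkenyl triflate with the terminal alkyne forms the C6'–C7' bond and leaves the E geometry of the enynol untouched.

Step 16
Reactants: 28 (2E)-5-[(4R)-4-[(tert-butyldimethylsilyl)oxy]-2,6,6-trimethylcyclohex-1-en-1-yl]-3-methylpent-2-en-4-yn-1-ol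
Product: 30 tributyl[(2E)-5-[(4R)-4-[(tert-butyldimethylsilyl)oxy]-2,6,6-trimethylcyclohex-1-en-1-yl]-3-methylpent-2-en-4-yn-1-yl]phosphonium bromide, via allylic bromide 29 (not isolated)
Conditions: CBr4 (1.1 equiv), PPh3 (1.1 equiv), CH2Cl2, −20 °C; then PBu3 (1.3 equiv), −20 °C → rt
Reagents that add atoms: carbon tetrabromide, BrC(Br)(Br)Br; tributylphosphine, CCCCP(CCCC)CCCC
Why: Appel bromination followed by SN2 displacement with tributylphosphine, both without an allyl cation, so the 9'E geometry of the enyne (which scrambles easily under ionising conditions) is kept.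

Step 17
Reactants: 30 tributyl[(2E)-5-[(4R)-4-[(tert-butyldimethylsilyl)oxy]-2,6,6-trimethylcyclohex-1-en-1-yl]-3-methylpent-2-en-4-yn-1-yl]phosphonium bromide; 31 (2E,4E,6E)-2,7-dimethylocta-2,4,6-trienedial
Product: 33 (2E,4E,6E,8E,10E)-13-[(4R)-4-[(tert-butyldimethylsilyl)oxy]-2,6,6-trimethylcyclohex-1-en-1-yl]-2,7,11-trimethyltrideca-2,4,6,8,10-pentaen-12-ynal, via C15 ylide 32 (not isolated)
Conditions: KOtBu, THF, −78 °C; ylide added to 31 (3 equiv), −78 → 0 °C, dark
Reagents that add atoms: none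
Why: Wittig olefination with an allylic tributylphosphonium ylide, which is E-selective for the new C11'=C12' bond, run by adding the ylide to an excess of the dialdehyde so that only one formyl group reacts.

Step 18
Reactants: 33 (2E,4E,6E,8E,10E)-13-[(4R)-4-[(tert-butyldimethylsilyl)oxy]-2,6,6-trimethylcyclohex-1-en-1-yl]-2,7,11-trimethyltrideca-2,4,6,8,10-pentaen-12-ynal
Product: 34 (2E,4E,6E,8E,10E)-13-[(4R)-4-[(tert-butyldimethylsilyl)oxy]-2,6,6-trimethylcyclohex-1-en-1-yl]-2,7,11-trimethyltrideca-2,4,6,8,10-pentaen-12-yn-1-ol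
Conditions: NaBH4, MeOH/THF, 0 °C, dark
Reagents that add atoms: none
Why: Borohydride 1,2-reduction of the polyenal to the primary allylic alcohol, which affects neither the alkyne nor the silyl ether.

Step 19
Reactants: 34 (2E,4E,6E,8E,10E)-13-[(4R)-4-[(tert-butyldimethylsilyl)oxy]-2,6,6-trimethylcyclohex-1-en-1-yl]-2,7,11-trimethyltrideca-2,4,6,8,10-pentaen-12-yn-1-ol
Product: 36 tributyl[(2E,4E,6E,8E,10E)-13-[(4R)-4-[(tert-butyldimethylsilyl)oxy]-2,6,6-trimethylcyclohex-1-en-1-yl]-2,7,11-trimethyltrideca-2,4,6,8,10-pentaen-12-yn-1-yl]phosphonium bromide, via polyenyl bromide 35 (not isolated)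
Conditions: CBr4 (1.1 equiv), PPh3 (1.1 equiv), CH2Cl2, −30 °C, dark; then PBu3 (1.3 equiv), −30 → 0 °C
Reagents that add atoms: carbon tetrabromide, BrC(Br)(Br)Br; tributylphosphine, CCCCP(CCCC)CCCC
Why: Appel bromination with immediate SN2 trapping of the labile polyenyl bromide by tributylphosphine at low temperature, which avoids a polyenyl cation that would scramble the double-bond geometry.

Step 20
Reactants: 36 tributyl[(2E,4E,6E,8E,10E)-13-[(4R)-4-[(tert-butyldimethylsilyl)oxy]-2,6,6-trimethylcyclohex-1-en-1-yl]-2,7,11-trimethyltrideca-2,4,6,8,10-pentaen-12-yn-1-yl]phosphonium bromide; 22 (2E,4E)-5-[(1S,2R,4S)-4-[(tert-butyldimethylsilyl)oxy]-2,6,6-trimethyl-1,2-bis[(trimethylsilyl)oxy]cyclohexyl]-3-methylpenta-2,4-dienal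
Product: 38 (all-E)-(3S,5R,6S,3'R)-3,3'-bis[(tert-butyldimethylsilyl)oxy]-5,6-bis[(trimethylsilyl)oxy]-7',8'-didehydro-5,6-dihydro-β,β-carotene, via C25 ylide 37 (not isolated)
Conditions: NaN(SiMe3)2 (1.05 equiv), THF, −78 °C; then 22, −78 → 0 °C, dark, argon
Reagents that add atoms: none
Why: E-selective Wittig olefination of the ring A dienal with the C25 tributylphosphonium ylide forms C11=C12, ring A being the electrophile so that no carbanion is conjugated to C7 next to the C6 silyloxy leaving group.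

Step 21
Reactants: 38 (all-E)-(3S,5R,6S,3'R)-3,3'-bis[(tert-butyldimethylsilyl)oxy]-5,6-bis[(trimethylsilyl)oxy]-7',8'-didehydro-5,6-dihydro-β,β-carotene
Product: 39 (all-E)-(3S,5R,6S,3'R)-7',8'-didehydro-5,6-dihydro-β,β-carotene-3,5,6,3'-tetrol (the target)
Conditions: Bu4NF (6 equiv), THF, 0 °C → rt, dark, argon
Reagents that add atoms: none
Why: Fluoride-induced cleavage of all four silyl ethers under non-acidic conditions, as the acid-labile tertiary allylic C6 hydroxyl and the polyene require.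

**Compound list**

1 | (R)-epichlorohydrin, (2R)-2-(chloromethyl)oxirane | ClC[C@H]1CO1 | starting material
2 | isopropenylmagnesium bromide | CC(=C)[Mg]Br | starting material
3 | (2R)-1-chloro-4-methylpent-4-en-2-ol | ClC[C@H](O)CC(C)=C | intermediate
4 | (2R)-2-(2-methylprop-2-en-1-yl)oxirane | CC(=C)C[C@@H]1CO1 | intermediate
5 | isobutyric acid | CC(C)C(O)=O | starting material
6 | dilithium 2-methylprop-1-ene-1,1-bis(olate), the isobutyric acid dianion | [Li+].[Li+].CC(C)=C([O-])[O-] | intermediate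
7 | dilithium (4R)-2,2,6-trimethyl-4-oxidohept-6-enoate | [Li+].[Li+].[O-]C(=O)C(C)(C)C[C@H]([O-])CC(C)=C | intermediate
8 | (5R)-3,3-dimethyl-5-(2-methylprop-2-en-1-yl)oxolan-2-one | CC(=C)C[C@H]1OC(=O)C(C)(C)C1 | intermediate
9 | ethyl vinyl ether | C=COCC | starting material
10 | 1-ethoxyvinyllithium | [Li]C(=C)OCC | intermediate
11 | (6R)-2-ethoxy-6-hydroxy-4,4,8-trimethylnona-1,8-dien-3-one | CCOC(=C)C(=O)C(C)(C)C[C@H](O)CC(C)=C | intermediate
12 | (6R)-6-[(tert-butyldimethylsilyl)oxy]-2-ethoxy-4,4,8-trimethylnona-1,8-dien-3-one | CCOC(=C)C(=O)C(C)(C)C[C@H](O[Si](C)(C)C(C)(C)C)CC(C)=C | intermediate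
13 | ethyl (5S)-5-[(tert-butyldimethylsilyl)oxy]-3,3-dimethyl-2,7-dioxooctanoate | CCOC(=O)C(=O)C(C)(C)C[C@H](O[Si](C)(C)C(C)(C)C)CC(C)=O | intermediate
14 | ethyl (1S,2R,4S)-4-[(tert-butyldimethylsilyl)oxy]-1,2-dihydroxy-2,6,6-trimethylcyclohexane-1-carboxylate | CCOC(=O)[C@]1(O)C(C)(C)C[C@H](O[Si](C)(C)C(C)(C)C)C[C@@]1(C)O | intermediate
15 | ethyl (1S,2R,4S)-4-[(tert-butyldimethylsilyl)oxy]-2,6,6-trimethyl-1,2-bis[(trimethylsilyl)oxy]cyclohexane-1-carboxylate | CCOC(=O)[C@]1(O[Si](C)(C)C)C(C)(C)C[C@H](O[Si](C)(C)C(C)(C)C)C[C@@]1(C)O[Si](C)(C)C | intermediate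
16 | [(1R,2R,4S)-4-[(tert-butyldimethylsilyl)oxy]-2,6,6-trimethyl-1,2-bis[(trimethylsilyl)oxy]cyclohexyl]methanol | OC[C@]1(O[Si](C)(C)C)C(C)(C)C[C@H](O[Si](C)(C)C(C)(C)C)C[C@@]1(C)O[Si](C)(C)C | intermediate
17 | (1S,2R,4S)-4-[(tert-butyldimethylsilyl)oxy]-2,6,6-trimethyl-1,2-bis[(trimethylsilyl)oxy]cyclohexane-1-carbaldehyde | O=C[C@]1(O[Si](C)(C)C)C(C)(C)C[C@H](O[Si](C)(C)C(C)(C)C)C[C@@]1(C)O[Si](C)(C)C | intermediate
18 | diethyl [(2E)-3-cyano-2-methylprop-2-en-1-yl]phosphonate | CCOP(=O)(OCC)C/C(C)=C/C#N | starting material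
19 | lithium salt of the allylic carbanion of 18 | [Li+].CCOP(=O)(OCC)[CH-]/C(C)=C/C#N | intermediate
20 | (2E,4E)-5-[(1S,2R,4S)-4-[(tert-butyldimethylsilyl)oxy]-2,6,6-trimethyl-1,2-bis[(trimethylsilyl)oxy]cyclohexyl]-3-methylpenta-2,4-dienenitrile | N#C/C=C(C)/C=C/[C@]1(O[Si](C)(C)C)C(C)(C)C[C@H](O[Si](C)(C)C(C)(C)C)C[C@@]1(C)O[Si](C)(C)C | intermediate
21 | N-(diisobutylalumanyl) aldimine of 22 | CC(C)C[Al](CC(C)C)N=C/C=C(C)/C=C/[C@]1(O[Si](C)(C)C)C(C)(C)C[C@H](O[Si](C)(C)C(C)(C)C)C[C@@]1(C)O[Si](C)(C)C | intermediate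
22 | (2E,4E)-5-[(1S,2R,4S)-4-[(tert-butyldimethylsilyl)oxy]-2,6,6-trimethyl-1,2-bis[(trimethylsilyl)oxy]cyclohexyl]-3-methylpenta-2,4-dienal | O=C/C=C(C)/C=C/[C@]1(O[Si](C)(C)C)C(C)(C)C[C@H](O[Si](C)(C)C(C)(C)C)C[C@@]1(C)O[Si](C)(C)C | intermediate
23 | (4R,6R)-4-hydroxy-2,2,6-trimethylcyclohexan-1-one (actinol) | CC1(C)C[C@H](O)C[C@@H](C)C1=O | starting material
24 | (4R,6R)-4-[(tert-butyldimethylsilyl)oxy]-2,2,6-trimethylcyclohexan-1-one | CC1(C)C[C@H](O[Si](C)(C)C(C)(C)C)C[C@@H](C)C1=O | intermediate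
25 | lithium (4R)-4-[(tert-butyldimethylsilyl)oxy]-2,6,6-trimethylcyclohex-1-en-1-olate | [Li+].CC1=C([O-])C(C)(C)C[C@H](O[Si](C)(C)C(C)(C)C)C1 | intermediate
26 | (4R)-4-[(tert-butyldimethylsilyl)oxy]-2,6,6-trimethylcyclohex-1-en-1-yl trifluoromethanesulfonate | CC1=C(OS(=O)(=O)C(F)(F)F)C(C)(C)C[C@H](O[Si](C)(C)C(C)(C)C)C1 | intermediate
27 | (2E)-3-methylpent-2-en-4-yn-1-ol | C#C/C(C)=C/CO | starting material
28 | (2E)-5-[(4R)-4-[(tert-butyldimethylsilyl)oxy]-2,6,6-trimethylcyclohex-1-en-1-yl]-3-methylpent-2-en-4-yn-1-ol | CC1=C(C#C/C(C)=C/CO)C(C)(C)C[C@H](O[Si](C)(C)C(C)(C)C)C1 | intermediate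
29 | (2E)-5-[(4R)-4-[(tert-butyldimethylsilyl)oxy]-2,6,6-trimethylcyclohex-1-en-1-yl]-3-methylpent-2-en-4-yn-1-yl bromide | CC1=C(C#C/C(C)=C/CBr)C(C)(C)C[C@H](O[Si](C)(C)C(C)(C)C)C1 | intermediate
30 | tributyl[(2E)-5-[(4R)-4-[(tert-butyldimethylsilyl)oxy]-2,6,6-trimethylcyclohex-1-en-1-yl]-3-methylpent-2-en-4-yn-1-yl]phosphonium bromide | CC1=C(C#C/C(C)=C/C[P+](CCCC)(CCCC)CCCC)C(C)(C)C[C@H](O[Si](C)(C)C(C)(C)C)C1.[Br-] | intermediate
31 | (2E,4E,6E)-2,7-dimethylocta-2,4,6-trienedial | O=C/C(C)=C/C=C/C=C(C)/C=O | starting material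
32 | tributylphosphonium ylide of 30 | CC1=C(C#C/C(C)=C/C=P(CCCC)(CCCC)CCCC)C(C)(C)C[C@H](O[Si](C)(C)C(C)(C)C)C1 | intermediate
33 | (2E,4E,6E,8E,10E)-13-[(4R)-4-[(tert-butyldimethylsilyl)oxy]-2,6,6-trimethylcyclohex-1-en-1-yl]-2,7,11-trimethyltrideca-2,4,6,8,10-pentaen-12-ynal | CC1=C(C#C/C(C)=C/C=C/C(C)=C/C=C/C=C(C)/C=O)C(C)(C)C[C@H](O[Si](C)(C)C(C)(C)C)C1 | intermediate
34 | (2E,4E,6E,8E,10E)-13-[(4R)-4-[(tert-butyldimethylsilyl)oxy]-2,6,6-trimethylcyclohex-1-en-1-yl]-2,7,11-trimethyltrideca-2,4,6,8,10-pentaen-12-yn-1-ol | CC1=C(C#C/C(C)=C/C=C/C(C)=C/C=C/C=C(C)/CO)C(C)(C)C[C@H](O[Si](C)(C)C(C)(C)C)C1 | intermediate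
35 | (2E,4E,6E,8E,10E)-13-[(4R)-4-[(tert-butyldimethylsilyl)oxy]-2,6,6-trimethylcyclohex-1-en-1-yl]-2,7,11-trimethyltrideca-2,4,6,8,10-pentaen-12-yn-1-yl bromide | CC1=C(C#C/C(C)=C/C=C/C(C)=C/C=C/C=C(C)/CBr)C(C)(C)C[C@H](O[Si](C)(C)C(C)(C)C)C1 | intermediate
36 | tributyl[(2E,4E,6E,8E,10E)-13-[(4R)-4-[(tert-butyldimethylsilyl)oxy]-2,6,6-trimethylcyclohex-1-en-1-yl]-2,7,11-trimethyltrideca-2,4,6,8,10-pentaen-12-yn-1-yl]phosphonium bromide | CC1=C(C#C/C(C)=C/C=C/C(C)=C/C=C/C=C(C)/C[P+](CCCC)(CCCC)CCCC)C(C)(C)C[C@H](O[Si](C)(C)C(C)(C)C)C1.[Br-] | intermediate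
37 | tributylphosphonium ylide of 36 | CC1=C(C#C/C(C)=C/C=C/C(C)=C/C=C/C=C(C)/C=P(CCCC)(CCCC)CCCC)C(C)(C)C[C@H](O[Si](C)(C)C(C)(C)C)C1 | intermediate
38 | (all-E)-(3S,5R,6S,3'R)-3,3'-bis[(tert-butyldimethylsilyl)oxy]-5,6-bis[(trimethylsilyl)oxy]-7',8'-didehydro-5,6-dihydro-β,β-carotene | CC1=C(C#C/C(C)=C/C=C/C(C)=C/C=C/C=C(C)/C=C/C=C(C)/C=C/[C@]2(O[Si](C)(C)C)C(C)(C)C[C@H](O[Si](C)(C)C(C)(C)C)C[C@@]2(C)O[Si](C)(C)C)C(C)(C)C[C@H](O[Si](C)(C)C(C)(C)C)C1 | intermediate
39 | (all-E)-(3S,5R,6S,3'R)-7',8'-didehydro-5,6-dihydro-β,β-carotene-3,5,6,3'-tetrol | CC1=C(C#C/C(C)=C/C=C/C(C)=C/C=C/C=C(C)/C=C/C=C(C)/C=C/[C@]2(O)C(C)(C)C[C@H](O)C[C@@]2(C)O)C(C)(C)C[C@H](O)C1 | target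

**Step count**

Total: 21 steps. Longest linear sequence: 14 steps (steps 1–12, 20, 21); the ring B branch is steps 13–19.

**Steps most likely to fail**

1. Step 7 (samarium pinacol). The ketyl may be reduced and protonated to the α-hydroxy ester before it adds to the ketone. Closure may go through the other chair, losing facial control relative to C3. Trivalent samarium may also trigger aldol closure between the methyl ketone and the keto ester.

2. Step 11 (olefination at C7). Addition to an aldehyde flanked by two fully substituted carbons may be slow. The intermediate alkoxide may then induce O-to-O migration of the C6 trimethylsilyl group or revert, instead of eliminating phosphate. Fallback from 17 back to 22: Takai iodo-olefination (CrCl2, CHI3, THF, 0 °C), whose small gem-dichromium reagent tolerates hindrance, should give (1S,2R,4S)-4-[(tert-butyldimethylsilyl)oxy]-1-[(E)-2-iodoethenyl]-2,6,6-trimethyl-1,2-bis[(trimethylsilyl)oxy]cyclohexane F1. Stille coupling (Pd2(dba)3, AsPh3, N-methylpyrrolidone, rt) with (2E)-3-(tributylstannyl)but-2-en-1-ol F2, made by stannylcupration of but-2-yn-1-ol, should give (2E,4E)-5-[(1S,2R,4S)-4-[(tert-butyldimethylsilyl)oxy]-2,6,6-trimethyl-1,2-bis[(trimethylsilyl)oxy]cyclohexyl]-3-methylpenta-2,4-dien-1-ol F3. MnO2 in CH2Cl2 would then oxidise F3 to 22.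

3. Step 5 (silylation of the ring-opened tautomer). The gem-dimethyl group may hold the material as the cyclic hemiketal, so that silylation stalls or goes to the anomeric oxygen, and the enol ether may hydrolyse during the long reaction. Fallback from 4 back to 12, acyclic throughout: lithiated isobutyronitrile (LiN(iPr)2, THF, −78 °C → rt) opens epoxide 4 to (4R)-4-hydroxy-2,2,6-trimethylhept-6-enenitrile F4. TBSCl/imidazole gives (4R)-4-[(tert-butyldimethylsilyl)oxy]-2,2,6-trimethylhept-6-enenitrile F5. iBu2AlH (toluene, −78 °C, wet SiO2) gives (4R)-4-[(tert-butyldimethylsilyl)oxy]-2,2,6-trimethylhept-6-enal F6. 1-Ethoxyvinyllithium (THF, −78 °C) gives (6R)-6-[(tert-butyldimethylsilyl)oxy]-2-ethoxy-4,4,8-trimethylnona-1,8-dien-3-ol F7 as a mixture of C3 epimers. Dess–Martin oxidation buffered with pyridine then gives 12.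

**Further compounds**

F1 | step 11 | (1S,2R,4S)-4-[(tert-butyldimethylsilyl)oxy]-1-[(E)-2-iodoethenyl]-2,6,6-trimethyl-1,2-bis[(trimethylsilyl)oxy]cyclohexane | I/C=C/[C@]1(O[Si](C)(C)C)C(C)(C)C[C@H](O[Si](C)(C)C(C)(C)C)C[C@@]1(C)O[Si](C)(C)C
F2 | step 11 | (2E)-3-(tributylstannyl)but-2-en-1-ol | CCCC[Sn](CCCC)(CCCC)/C(C)=C/CO
F3 | step 11 | (2E,4E)-5-[(1S,2R,4S)-4-[(tert-butyldimethylsilyl)oxy]-2,6,6-trimethyl-1,2-bis[(trimethylsilyl)oxy]cyclohexyl]-3-methylpenta-2,4-dien-1-ol | OC/C=C(C)/C=C/[C@]1(O[Si](C)(C)C)C(C)(C)C[C@H](O[Si](C)(C)C(C)(C)C)C[C@@]1(C)O[Si](C)(C)C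
F4 | step 5 | (4R)-4-hydroxy-2,2,6-trimethylhept-6-enenitrile | N#CC(C)(C)C[C@H](O)CC(C)=C
F5 | step 5 | (4R)-4-[(tert-butyldimethylsilyl)oxy]-2,2,6-trimethylhept-6-enenitrile | N#CC(C)(C)C[C@H](O[Si](C)(C)C(C)(C)C)CC(C)=C
F6 | step 5 | (4R)-4-[(tert-butyldimethylsilyl)oxy]-2,2,6-trimethylhept-6-enal | O=CC(C)(C)C[C@H](O[Si](C)(C)C(C)(C)C)CC(C)=C
F7 | step 5 | (6R)-6-[(tert-butyldimethylsilyl)oxy]-2-ethoxy-4,4,8-trimethylnona-1,8-dien-3-ol (C3 epimers) | CCOC(=C)C(O)C(C)(C)C[C@H](O[Si](C)(C)C(C)(C)C)CC(C)=C
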